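The oxidised geranyl chain is cut at its head-to-tail isoprene junction, the bond between the CH2 on the quaternary oxirane carbon and the lactone O–CH carbon. This carbinol carbon is the aldehyde of a dioxolanone made from (R)-citramalic acid, which supplies the lactone CH2, the C(OH)CH3 stereocentre and the carbonyl. A tryptophan-oxazaborolidinone-controlled vinylogous Mukaiyama aldol with the silyl dienol ether of prenal, a mimic of prenyl transfer, forms this bond, the new carbinol stereocentre and the E-trisubstituted alkene; the 1,4-related hydroxyl and masked carboxyl then close the γ-lactone ring. Luche reduction, Sharpless epoxidation and Mitsunobu etherification with 7-hydroxy-8-methoxycoumarin complete the target.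

Key step: step 5

Assumption: (R)-citramalic acid, prenal and 7-hydroxy-8-methoxycoumarin are taken as purchasable.

Remark on descriptors: the spatial arrangement at the lactone O–CH carbon is the same in compounds 7 to 12; its CIP label is R while the side chain carries the alkene and becomes S once the oxirane is present, only because the priorities switch.

Step 1
Reactants: 1 (R)-citramalic acid
Product: 2 [(4R)-2,2,4-trimethyl-5-oxo-1,3-dioxolan-4-yl]acetic acid
Conditions: 2,2-dimethoxypropane, TsOH·H2O (cat.), acetone, rt
Reagents that add atoms: 2,2-dimethoxypropane, COC(C)(C)OC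
Why: Acid-catalysed transacetalisation (acetonide formation) ties the tertiary hydroxyl and its geminal carboxyl into the five-membered dioxolanone, which is favoured over the six-membered alternative, and leaves the CH2CO2H arm free without touching the quaternary stereocentre.

Step 2
Reactants: 2 [(4R)-2,2,4-trimethyl-5-oxo-1,3-dioxolan-4-yl]acetic acid
Product: 3 (5R)-5-(2-hydroxyethyl)-2,2,5-trimethyl-1,3-dioxolan-4-one
Conditions: BH3·SMe2, THF, 0 °C to rt; MeOH quench
Reagents that add atoms: none
Why: Chemoselective borane reduction, in which the free carboxylic acid is reduced through its acyloxyborane far faster than the dioxolanone ester, so only the acetic acid arm becomes CH2OH.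

Step 3
Reactants: 3 (5R)-5-(2-hydroxyethyl)-2,2,5-trimethyl-1,3-dioxolan-4-one
Product: 4 [(4R)-2,2,4-trimethyl-5-oxo-1,3-dioxolan-4-yl]acetaldehyde
Conditions: Dess–Martin periodinane, CH2Cl2, 0 °C to rt
Reagents that add atoms: none
Why: Dess–Martin oxidation stops cleanly at the aldehyde under non-basic conditions, which avoids β-elimination of the acetal oxygen and keeps the dioxolanone intact.

Step 4
Reactants: 5 3-methylbut-2-enal (prenal)
Product: 6 (E)-tert-butyldimethyl[(3-methylbuta-1,3-dien-1-yl)oxy]silane
Conditions: TBSOTf, Et3N, Et2O, 0 °C to rt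
Reagents that add atoms: tert-butyldimethylsilyl triflate, CC(C)(C)[Si](C)(C)OS(=O)(=O)C(F)(F)F
Why: Silyl dienol ether formation, in which O-silylation of the enal followed by γ-deprotonation by Et3N gives the 1-silyloxy diene, the E enol ether being expected to predominate.

Step 5
Reactants: 4 [(4R)-2,2,4-trimethyl-5-oxo-1,3-dioxolan-4-yl]acetaldehyde; 6 (E)-tert-butyldimethyl[(3-methylbuta-1,3-dien-1-yl)oxy]silane
Product: 8 (2E)-4-[(2R,4R)-4-hydroxy-4-methyl-5-oxooxolan-2-yl]-3-methylbut-2-enal (side chain cis to the ring methyl), via aldol adduct 7 (not isolated)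
Conditions: (S)-4-(1H-indol-3-ylmethyl)-2-phenyl-3-tosyl-1,3,2-oxazaborolidin-5-one (50 mol %), iPrOH (1.1 equiv), EtCN, −78 °C; then (±)-camphor-10-sulfonic acid (cat.), CH2Cl2, rt
Reagents that add atoms: none
Why: The boron Lewis acid activates the aldehyde of 4 and the terminal CH2 (γ-carbon) of silyl dienol ether 6 attacks it, so the new C–C bond joins the chain CH2 to the future lactone O–CH carbon just as an isopentenyl unit attacks a prenyl cation in terpene chain growth, and loss of silicon to iPrOH leaves the conjugated enal. The closest known reaction type is the oxazaborolidinone-promoted asymmetric vinylogous Mukaiyama aldol reaction of aldehyde-derived silyl dienol ethers. The γ-lactone ring then closes by 5-exo-trig acyl substitution of the new hydroxyl on the dioxolanone carbonyl, with loss of acetone, which also frees the tertiary hydroxyl. The new carbinol stereocentre is set by the L-tryptophan-derived promoter, since in the accepted stacking model (formyl C–H···O contact to the ring oxygen, indole stacked over the bound C=O) the Si face is shielded and addition should occur on the Re face, which places the side chain cis to the ring methyl after lactonisation; the quaternary centre comes unchanged from citramalic acid. The step needs γ- over α-attack (secured by the conjugation kept in the γ-adduct and by sterics), E geometry (secured by the s-trans diene, which puts the methyl next to the small enol-ether hydrogen) and aldehyde-over-ester chemoselectivity (the aldehyde is the most basic and most electrophilic carbonyl present).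

Step 6
Reactants: 8 (2E)-4-[(2R,4R)-4-hydroxy-4-methyl-5-oxooxolan-2-yl]-3-methylbut-2-enal
Product: 9 (3R,5R)-3-hydroxy-5-[(2E)-4-hydroxy-2-methylbut-2-en-1-yl]-3-methyloxolan-2-one
Conditions: NaBH4, CeCl3·7H2O, MeOH, −78 °C
Reagents that add atoms: none
Why: Luche reduction, in which CeCl3-assisted NaBH4 reduces the conjugated aldehyde in 1,2-fashion at low temperature much faster than it attacks the lactone, and the E alkene is untouched.

Step 7
Reactants: 9 (3R,5R)-3-hydroxy-5-[(2E)-4-hydroxy-2-methylbut-2-en-1-yl]-3-methyloxolan-2-one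
Product: 10 (3R,5S)-3-hydroxy-5-{[(2R,3R)-3-(hydroxymethyl)-2-methyloxiran-2-yl]methyl}-3-methyloxolan-2-one
Conditions: Ti(OiPr)4, D-(−)-diethyl tartrate, tBuOOH, 4 Å MS, CH2Cl2, −20 °C
Reagents that add atoms: tert-butyl hydroperoxide, CC(C)(C)OO
Why: Sharpless asymmetric epoxidation of the E-trisubstituted allylic alcohol, in which the D-(−)-tartrate titanium complex delivers oxygen to the alkene face that gives the (2R,3R)-oxirane (the mirror image of the 2S,3S outcome known for L-(+)-tartrate with geraniol-type alcohols), syn addition keeps CH2OH and the lactone-bearing CH2 trans, and reagent control should override the remote lactone stereocentres.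

Step 8
Reactants: 10 (3R,5S)-3-hydroxy-5-{[(2R,3R)-3-(hydroxymethyl)-2-methyloxiran-2-yl]methyl}-3-methyloxolan-2-one; 11 7-hydroxy-8-methoxy-2H-chromen-2-one
Product: 12 7-{[(2R,3R)-3-{[(2S,4R)-4-hydroxy-4-methyl-5-oxooxolan-2-yl]methyl}-3-methyloxiran-2-yl]methoxy}-8-methoxy-2H-chromen-2-one (target)
Conditions: PPh3, DIAD, THF, 0 °C to rt
Reagents that add atoms: none
Why: Mitsunobu etherification, in which the acidic coumarin 7-OH displaces the activated primary oxygen by SN2 at CH2, a carbon that is not stereogenic, while the oxirane and the tertiary alcohol do not react.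

Compound list
1 | (R)-(−)-citramalic acid, (2R)-2-hydroxy-2-methylbutanedioic acid | OC(=O)C[C@@](C)(O)C(=O)O | starting material
2 | [(4R)-2,2,4-trimethyl-5-oxo-1,3-dioxolan-4-yl]acetic acid | OC(=O)C[C@@]1(C)OC(C)(C)OC1=O | intermediate
3 | (5R)-5-(2-hydroxyethyl)-2,2,5-trimethyl-1,3-dioxolan-4-one | OCC[C@@]1(C)OC(C)(C)OC1=O | intermediate
4 | [(4R)-2,2,4-trimethyl-5-oxo-1,3-dioxolan-4-yl]acetaldehyde | O=CC[C@@]1(C)OC(C)(C)OC1=O | intermediate
5 | 3-methylbut-2-enal (prenal) | CC(C)=CC=O | starting material
6 | (E)-tert-butyldimethyl[(3-methylbuta-1,3-dien-1-yl)oxy]silane | C=C(C)/C=C/O[Si](C)(C)C(C)(C)C | intermediate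
7 | aldol adduct, (5R)-5-[(2R,4E)-2-hydroxy-4-methyl-6-oxohex-4-en-1-yl]-2,2,5-trimethyl-1,3-dioxolan-4-one | O=C/C=C(\C)C[C@@H](O)C[C@@]1(C)OC(C)(C)OC1=O | intermediate
8 | (2E)-4-[(2R,4R)-4-hydroxy-4-methyl-5-oxooxolan-2-yl]-3-methylbut-2-enal | O=C/C=C(\C)C[C@@H]1C[C@@](C)(O)C(=O)O1 | intermediate
9 | (3R,5R)-3-hydroxy-5-[(2E)-4-hydroxy-2-methylbut-2-en-1-yl]-3-methyloxolan-2-one | OC/C=C(\C)C[C@@H]1C[C@@](C)(O)C(=O)O1 | intermediate
10 | (3R,5S)-3-hydroxy-5-{[(2R,3R)-3-(hydroxymethyl)-2-methyloxiran-2-yl]methyl}-3-methyloxolan-2-one | OC[C@H]1O[C@]1(C)C[C@@H]2C[C@@](C)(O)C(=O)O2 | intermediate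
11 | 7-hydroxy-8-methoxy-2H-chromen-2-one | COc1c(O)ccc2ccc(=O)oc12 | starting material
12 | 7-{[(2R,3R)-3-{[(2S,4R)-4-hydroxy-4-methyl-5-oxooxolan-2-yl]methyl}-3-methyloxiran-2-yl]methoxy}-8-methoxy-2H-chromen-2-one | COc1c(OC[C@H]2O[C@]2(C)C[C@@H]2C[C@@](C)(O)C(=O)O2)ccc2ccc(=O)oc12 | target

Total step count: 8. Longest linear sequence: 7 steps (steps 1, 2, 3, 5, 6, 7 and 8, from compound 1).

Steps most likely to fail

Step 5. Facial selectivity may be poor if the dioxolanone oxygens compete with the aldehyde for boron or if the substrate is mismatched with the promoter; the alkene geometry may erode, and the δ-hydroxy enal may dehydrate during the acid treatment. The fallback sets out from aldehyde 4 and comes back at allylic alcohol 9. Asymmetric propargylation of 4 with allenylboronic acid pinacol ester under 3,3'-bis(2,4,6-triisopropylphenyl)-1,1'-binaphthyl-2,2'-diyl hydrogen phosphate (the antipode that sends the allenyl unit to the Re face) should give the homopropargylic alcohol F1. Camphorsulfonic acid then closes it to the propargyl lactone F2. Zirconium-catalysed methylalumination (AlMe3, Cp2ZrCl2, CH2Cl2, then I2) fixes the E geometry by syn addition and should give the vinyl iodide F3. Stille coupling of F3 with (tributylstannyl)methanol and Pd(PPh3)4 returns to 9.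

Step 8. The oxirane may be opened by the phenoxide or by the betaine, or the epoxy alcohol may rearrange before substitution. The fallback sets out from allylic alcohol 9 and comes back at target 12. Mitsunobu etherification of 9 with 11 (PPh3, DIAD) should give the allyl aryl ether F4. Shi epoxidation of F4 with 1,2:4,5-di-O-isopropylidene-β-D-erythro-2,3-hexodiulo-2,6-pyranose (Oxone, K2CO3 buffer, MeCN/dimethoxymethane, 0 °C) is expected by the spiro transition-state model to give the (2R,3R)-oxirane of this E-trisubstituted alkene, that is 12; the electron-poor coumarin alkene should not react.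

Step 2. The hydroxyethyl dioxolanone may translactonise prematurely with loss of acetone, or the dioxolanone may be over-reduced. The fallback sets out from acid 2 and comes back at aldehyde 4. Coupling of 2 with ethanethiol (EDC·HCl, 4-(dimethylamino)pyridine, CH2Cl2) should give the S-ethyl thioester F5. Fukuyama reduction of F5 (Et3SiH, Pd/C, acetone, rt) gives 4 directly, so no free alcohol is ever formed.

Further compounds
F1 | step 5 | homopropargylic alcohol, (5R)-5-[(2R)-2-hydroxypent-4-yn-1-yl]-2,2,5-trimethyl-1,3-dioxolan-4-one | C#CC[C@@H](O)C[C@@]1(C)OC(C)(C)OC1=O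
F2 | step 5 | propargyl lactone, (3R,5R)-3-hydroxy-3-methyl-5-(prop-2-yn-1-yl)oxolan-2-one | C#CC[C@@H]1C[C@@](C)(O)C(=O)O1
F3 | step 5 | vinyl iodide, (3R,5R)-3-hydroxy-5-[(2E)-3-iodo-2-methylprop-2-en-1-yl]-3-methyloxolan-2-one | I/C=C(\C)C[C@@H]1C[C@@](C)(O)C(=O)O1
F4 | step 8 | allyl aryl ether, 7-{[(2E)-4-[(2R,4R)-4-hydroxy-4-methyl-5-oxooxolan-2-yl]-3-methylbut-2-en-1-yl]oxy}-8-methoxy-2H-chromen-2-one | COc1c(OC/C=C(\C)C[C@@H]2C[C@@](C)(O)C(=O)O2)ccc2ccc(=O)oc12
F5 | step 2 | S-ethyl thioester, S-ethyl [(4R)-2,2,4-trimethyl-5-oxo-1,3-dioxolan-4-yl]ethanethioate | CCSC(=O)C[C@@]1(C)OC(C)(C)OC1=O
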